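5 questions on 4 flasks come down to one comparison: how long substrate lives against how long second reagent takes to arrive.

| flask | substrate | coupling partner | second reagent | third reagent | capture agent | temperature | remark | time |
|---|---|---|---|---|---|---|---|---|
| teal | 0.10 M | 1.5 equiv | 2 equiv | 0.50 equiv | 0.010 M | 85 °C | run made earlier |  |
| green | 0.10 M | 1.5 equiv | 2 equiv | 0.50 equiv | 0.0050 M | 96 °C | run made earlier |  |
| ochre | 0.10 M | 1.5 equiv | 2 equiv | 0.50 equiv | 0.020 M | 85 °C | run made earlier |  |
| larch | 0.10 M | 1.50 equiv | 2.00 equiv | 0.500 equiv (fed, over 30 min) | 0.0100 M | 90 °C | all else is in the flask from the start; the feed brings no volume worth counting | 2.5 h |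
| elm | 0.10 M | 1.50 equiv | 2.00 equiv | 0.500 equiv | 0.0100 M |  | everything together at the start at 70 °C, warmed to 90 °C at 30 min | 2.5 h |
| ash | 0.10 M | 1.50 equiv | 2.00 equiv | 0.500 equiv | 0.0100 M | 90 °C | everything together at the start | 2.5 h |
| maple | 0.10 M | 1.50 equiv | 2.00 equiv (fed, over 30 min) | 0.500 equiv | 0.0100 M |  | the addition at 70 °C, then warmed to 90 °C; the feed brings no volume worth counting | 2.5 h |

- teal (time / h: target / %, side product / %): 0.200: 0, 13.9; 0.667: 3.8, 13.8; 1.33: 6.0, 15.0; 2.00: 11.8, 14.4; 2.50: 13.0, 13.9
- green (time / h: target / %, side product / %): 0.250: 1.3, 14.3; 0.833: 8.3, 14.9; 1.33: 14.0, 14.0; 2.00: 23.6, 14.7; 3.00: 34.5, 14.7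
- ochre (time / h: target / %, side product / %): 0.250: 1.7, 13.8; 0.417: 0, 15.3; 0.833: 3.3, 13.9; 1.50: 5.2, 15.8; 3.00: 17.6, 13.2

(standard deviation of a reading: 1 percentage point)

* the flask that comes out highest in share of target in target plus side product, or "all alike" when all lie within 1.5 percentage points (larch / elm / ash / maple / all alike)
* share of target in target plus side product at the end, larch
* share of target in target plus side product at the end, elm
* share of target in target plus side product at the end, ash
* share of target in target plus side product at the end, maple

- the numbers in the tables scatter with a standard deviation of 1 percentage point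

This reckoning assumes that coupling partner and second reagent both consume substrate, and that the flat side product marks the end of substrate. The teal side product averages

burst = 14.2%

so the selectivity factor, side product per substrate coupled at full charges, is

r = burst/(1 − burst) = 0.166

The first teal reading, at 0.200 h, already lies on that plateau. Taken as 2.3 lifetimes, it leaves a gap of 1.42%, near the scatter, so this reckoning takes 0.0870 h as an upper estimate of the life of substrate at 85 °C. Read from the last readings, target forms 2.21 times as fast in green as in teal, though these two runs differ in capture agent as well as in temperature. If coupling warms by that same factor, the upper estimate of the life at 70 °C is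

τ = 0.257 h

The maple feed lasts 30 min, longer than that life. Second reagent climbs linearly, so substrate meets on average this part of the full charge, the feed cover:

cover = τ/30 min = 0.513

The upper estimate of side product in maple is then

r·cover/(1 + r·cover) = 7.83%

Larch and elm leave second reagent at full charge, so they should keep the burst. With the teal end target 13.0% as a stand-in, maple reckons at 62.4% and ash at 47.8%, so this reckoning names maple, above ash by 15 points against a margin of 1.5 points.

The forecast gave 55% for larch, 54% for elm, 56% for ash and 53% for maple, named ash, and noted “The runs say nothing about how feeding changes the burst”.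

The flask gives maple, at 74.3%, with ash at 58.7%, larch at 58.6% and elm at 56.2%.

    substrate + coupling partner → intermediate A (k = 0.0680 /M/s, Ea = 82.0 kJ/mol)
    substrate + second reagent → side product (k = 0.00590 /M/s, Ea = 87.0 kJ/mol)
    intermediate A + capture agent → trapped intermediate (k = 0.00180 /M/s, Ea = 94.0 kJ/mol)
    second reagent + intermediate A → intermediate B (k = 4.30 × 10⁻⁴ /M/s, Ea = 71.0 kJ/mol)
    third reagent + intermediate B → target (k = 0.00440 /M/s, Ea = 60.0 kJ/mol)
    (constants at 90 °C)

At 2.50 h, maple holds 6.27% side product and ash 14.2%. Read back through r, the maple figure is a cover of 0.404, below the upper estimate. In this reckoning both r and the life go inversely with coupling partner, so for maple with 3.80 equiv of coupling partner, all else held, the cover takes the side product to 0.977%. That neighbour flask holds 0.614%, and its share of target is 96.9%.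

The numbers in the tables were generated by integration with constants of no real substance, noise included.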